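**Strategy.** Numbering the carbon chain from the alkyne CH (C1) to the ethyl CH3 (C15), the oxocene is the ring O–C7–C8–C9=C10–C11–C12–C13. The route rests on cutting C7–C8: C7 sits α to the ring oxygen and C8 is allylic to the Z C9=C10 alkene, so with C6 as an amide carbonyl an α-alkoxy enolate can displace an allylic chloride. One base-mediated step then closes the eight-membered ring, forms C7–C8 and sets C7 cis to C13. The precursor is an acyclic N,N-dimethyl (C13-oxy)acetamide with a (Z)-allylic chloride at C8, a PMB ether at C12 and the syn C12/C13 pair from an alkoxyallylboration of propanal; the amide later accepts C4–C5.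

Key step: step 9

Remark: the allylborane made from (+)-α-pinene is taken to add to the Si face of propanal, its usual sense with unbranched aldehydes, which leads to the (3R,4R) alcohol 8.
Remark: a two-carbon 2-oxidoethyl ylide adding to a C10 aldehyde would favour the E-alkene, so the Z C9=C10 bond is made with the ylide on C10 and a silyloxyacetaldehyde.

Step 1
Reactants: 1 allyl 4-methoxybenzyl ether; 2 (−)-B-methoxydiisopinocampheylborane [(−)-Ipc2BOMe, from (+)-α-pinene]; 3 propanal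
Product: 8 (3R,4R)-4-[(4-methoxybenzyl)oxy]hex-5-en-3-ol, via lithiated allyl ether 4 (not isolated), via borate complex 5 (not isolated), via Z-alkoxyallylborane 6 (not isolated), via borinate adduct 7 (not isolated)
Conditions: s-BuLi, THF, −78 °C; 2, −78 °C; BF3·OEt2; 3, −78 °C → rt; then 3 M NaOH, 30% H2O2
Reagents that add atoms: sec-butyllithium, [Li]C(C)CC (lithium of 4 and 5 only)
Why: Brown-type (Z)-γ-alkoxyallylboration, in which the chelated Z-oxyallyl anion is borylated at its CH2 terminus and the Z-allylborane adds to propanal through a closed chair transition state, the Z geometry fixing the syn C12/C13 relationship and the isopinocampheyl groups directing attack to the Si face of the aldehyde, so both centres should form as (3R,4R).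

Step 2
Reactants: 8 (3R,4R)-4-[(4-methoxybenzyl)oxy]hex-5-en-3-ol; 9 2-chloro-N,N-dimethylacetamide
Product: 10 2-{[(3R,4R)-4-[(4-methoxybenzyl)oxy]hex-5-en-3-yl]oxy}-N,N-dimethylacetamide
Conditions: NaH, n-Bu4NI (cat.), THF, 0 °C → rt
Reagents that add atoms: none
Why: Williamson etherification, the sodium alkoxide of 8 displacing chloride from the activated α-chloro amide by SN2 without touching C12 or C13.

Step 3
Reactants: 10 2-{[(3R,4R)-4-[(4-methoxybenzyl)oxy]hex-5-en-3-yl]oxy}-N,N-dimethylacetamide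
Product: 12 2-{[(3R,4R)-6-hydroxy-4-[(4-methoxybenzyl)oxy]hexan-3-yl]oxy}-N,N-dimethylacetamide, via alkyldicyclohexylborane 11 (not isolated)
Conditions: Cy2BH (from BH3·SMe2, cyclohexene), THF, 0 °C → rt; then 3 M NaOH, 30% H2O2, 0 °C
Reagents that add atoms: hydrogen peroxide, OO (hydroxyl oxygen); dicyclohexylborane, B(C1CCCCC1)C1CCCCC1 (boron of 11 only)
Why: Hydroboration–oxidation with a hindered dialkylborane should place boron on the terminal carbon C10 and leave the tertiary amide alone at this temperature, and the peroxide step replaces boron by OH without affecting the stereocentres.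

Step 4
Reactants: 12 2-{[(3R,4R)-6-hydroxy-4-[(4-methoxybenzyl)oxy]hexan-3-yl]oxy}-N,N-dimethylacetamide
Product: 13 2-{[(3R,4R)-6-iodo-4-[(4-methoxybenzyl)oxy]hexan-3-yl]oxy}-N,N-dimethylacetamide
Conditions: I2, PPh3, imidazole, CH2Cl2, 0 °C → rt
Reagents that add atoms: iodine, II
Why: Appel-type iodination, the primary oxyphosphonium group being displaced by iodide (SN2) under near-neutral conditions that the PMB ether and the amide tolerate.

Step 5
Reactants: 13 2-{[(3R,4R)-6-iodo-4-[(4-methoxybenzyl)oxy]hexan-3-yl]oxy}-N,N-dimethylacetamide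
Product: 14 [(3R,4R)-4-[2-(dimethylamino)-2-oxoethoxy]-3-[(4-methoxybenzyl)oxy]hexyl]triphenylphosphonium iodide
Conditions: PPh3, MeCN, 80 °C
Reagents that add atoms: triphenylphosphine, c1ccc(cc1)P(c1ccccc1)c1ccccc1
Why: SN2 quaternisation of triphenylphosphine by the unhindered primary iodide should give the Wittig salt, the ether oxygens being too weakly nucleophilic to compete.

Step 6
Reactants: 14 [(3R,4R)-4-[2-(dimethylamino)-2-oxoethoxy]-3-[(4-methoxybenzyl)oxy]hexyl]triphenylphosphonium iodide; 15 (tert-butyldimethylsilyloxy)acetaldehyde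
Product: 17 2-{[(3R,4R,6Z)-8-[(tert-butyldimethylsilyl)oxy]-4-[(4-methoxybenzyl)oxy]oct-6-en-3-yl]oxy}-N,N-dimethylacetamide, via phosphonium ylide 16 (not isolated)
Conditions: NaHMDS (1.0 equiv), THF, −78 → 0 °C; 15, −78 °C → rt
Reagents that add atoms: none
Why: Wittig olefination of a non-stabilised ylide under lithium-free conditions passes through the kinetically favoured cis-oxaphosphetane and should give the Z C9=C10 alkene, the phosphonium α-hydrogens being more acidic than those of the amide so that one equivalent of base forms only the ylide.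

Step 7
Reactants: 17 2-{[(3R,4R,6Z)-8-[(tert-butyldimethylsilyl)oxy]-4-[(4-methoxybenzyl)oxy]oct-6-en-3-yl]oxy}-N,N-dimethylacetamide
Product: 18 2-{[(3R,4R,6Z)-8-hydroxy-4-[(4-methoxybenzyl)oxy]oct-6-en-3-yl]oxy}-N,N-dimethylacetamide
Conditions: TBAF, THF, 0 °C → rt
Reagents that add atoms: none
Why: Fluoride-mediated cleavage of the primary silyl ether should release the Z-allylic alcohol without affecting the PMB ether, the amide or the alkene geometry.

Step 8
Reactants: 18 2-{[(3R,4R,6Z)-8-hydroxy-4-[(4-methoxybenzyl)oxy]oct-6-en-3-yl]oxy}-N,N-dimethylacetamide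
Product: 20 2-{[(3R,4R,6Z)-8-chloro-4-[(4-methoxybenzyl)oxy]oct-6-en-3-yl]oxy}-N,N-dimethylacetamide, via allylic mesylate 19 (not isolated)
Conditions: MsCl, 2,4,6-collidine, LiCl, DMF, 0 °C
Reagents that add atoms: lithium chloride, [Li+].[Cl-] (chlorine of 20); methanesulfonyl chloride, CS(=O)(=O)Cl (mesyl group of 19 only)
Why: Collington–Meyers chlorination, the mesylate formed in situ being displaced by chloride at the primary carbon (SN2, no allylic shift), so the Z geometry is kept and no free acid threatens the PMB ether.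

Step 9
Reactants: 20 2-{[(3R,4R,6Z)-8-chloro-4-[(4-methoxybenzyl)oxy]oct-6-en-3-yl]oxy}-N,N-dimethylacetamide
Product: 22 (2R,7R,8R)-8-ethyl-7-[(4-methoxybenzyl)oxy]-N,N-dimethyl-3,6,7,8-tetrahydro-2H-oxocine-2-carboxamide, via lithium amide enolate 21 (not isolated)
Conditions: LiHMDS (1.2 equiv), THF (0.01 M), −78 °C → rt
Reagents that add atoms: lithium hexamethyldisilazide, [Li]N([Si](C)(C)C)[Si](C)(C)C (lithium of 21 only)
Why: LiHMDS removes an α-proton of the α-alkoxy acetamide to give the chelated Z(O)-lithium enolate 21, whose carbon C7 attacks the primary allylic carbon C8 and expels chloride, forming the C7–C8 bond. The closest known reaction type is the intramolecular alkylation of α-alkoxy amide enolates by cis-allylic halides, established for cis-α,α'-disubstituted oxocenes. The oxocene closes in an 8-exo-tet mode, the breaking C8–Cl bond lying outside the new ring. C7 is controlled by the existing C13 centre: in the folded transition state the C13–H bond eclipses the enolate plane and both the ethyl group and the amide sit pseudo-equatorially, so the new bond forms cis to the ethyl group across the ring oxygen, giving (7R). The step needs SN2 attack at C8 and not SN2′ attack at C10 (which would give a vinyl tetrahydropyran), and ring closure and not intermolecular alkylation. The Z alkene holds C8, not C10, within reach of the enolate carbon, the gauche C12–O/C13–O arrangement pre-folds the chain, the dialkylamide enolate is reactive without self-condensing, and high dilution suppresses dimers.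

Step 10
Reactants: 22 (2R,7R,8R)-8-ethyl-7-[(4-methoxybenzyl)oxy]-N,N-dimethyl-3,6,7,8-tetrahydro-2H-oxocine-2-carboxamide; 23 (1,3-dioxolan-2-ylmethyl)magnesium bromide
Product: 25 2-(1,3-dioxolan-2-yl)-1-[(2R,7R,8R)-8-ethyl-7-[(4-methoxybenzyl)oxy]-3,6,7,8-tetrahydro-2H-oxocin-2-yl]ethan-1-one, via magnesium hemiaminal 24 (not isolated)
Conditions: 23 (0.5 M in THF), THF, 0 °C; then H2O (pH 7 buffer)
Reagents that add atoms: none
Why: Acyl substitution of the α-alkoxy N,N-dimethylamide by the Grignard reagent should stop at the chelated tetrahedral magnesium hemiaminal, which collapses to the ketone only on aqueous work-up, so over-addition and C7 epimerisation are avoided (Weinreb-type direct ketone synthesis).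

Step 11
Reactants: 25 2-(1,3-dioxolan-2-yl)-1-[(2R,7R,8R)-8-ethyl-7-[(4-methoxybenzyl)oxy]-3,6,7,8-tetrahydro-2H-oxocin-2-yl]ethan-1-one
Product: 26 (1R)-2-(1,3-dioxolan-2-yl)-1-[(2R,7R,8R)-8-ethyl-7-[(4-methoxybenzyl)oxy]-3,6,7,8-tetrahydro-2H-oxocin-2-yl]ethan-1-ol
Conditions: L-Selectride, THF, −78 °C; then H2O
Reagents that add atoms: none
Why: Felkin–Anh reduction with the bulky, non-chelating L-Selectride, in which the C7–O bond lies antiperiplanar to the incoming hydride and attack past the C7 hydrogen should give the (6R) alcohol, syn to the ring oxygen.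

Step 12
Reactants: 26 (1R)-2-(1,3-dioxolan-2-yl)-1-[(2R,7R,8R)-8-ethyl-7-[(4-methoxybenzyl)oxy]-3,6,7,8-tetrahydro-2H-oxocin-2-yl]ethan-1-ol
Product: 27 (1R)-2-(1,3-dioxolan-2-yl)-1-[(2R,7R,8R)-8-ethyl-7-[(4-methoxybenzyl)oxy]-3,6,7,8-tetrahydro-2H-oxocin-2-yl]ethyl acetate
Conditions: Ac2O, pyridine, DMAP (cat.), CH2Cl2, rt
Reagents that add atoms: acetic anhydride, CC(=O)OC(C)=O
Why: DMAP-catalysed acylation of the secondary alcohol installs the C6 acetate of the target, which also protects C6 through the remaining steps.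

Step 13
Reactants: 27 (1R)-2-(1,3-dioxolan-2-yl)-1-[(2R,7R,8R)-8-ethyl-7-[(4-methoxybenzyl)oxy]-3,6,7,8-tetrahydro-2H-oxocin-2-yl]ethyl acetate
Product: 28 (1R)-2-(1,3-dioxolan-2-yl)-1-[(2R,7R,8R)-8-ethyl-7-hydroxy-3,6,7,8-tetrahydro-2H-oxocin-2-yl]ethyl acetate
Conditions: DDQ, CH2Cl2–pH 7 buffer (10:1), 0 °C → rt
Reagents that add atoms: none
Why: Oxidative cleavage of the PMB ether by DDQ (benzylic hydride abstraction, then hydrolysis of the oxocarbenium ion) should free the C12 hydroxyl with retention and leave the acetate, the dioxolane and the ring alkene intact.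

Step 14
Reactants: 28 (1R)-2-(1,3-dioxolan-2-yl)-1-[(2R,7R,8R)-8-ethyl-7-hydroxy-3,6,7,8-tetrahydro-2H-oxocin-2-yl]ethyl acetate
Product: 29 (1R)-1-[(2R,7S,8R)-7-bromo-8-ethyl-3,6,7,8-tetrahydro-2H-oxocin-2-yl]-2-(1,3-dioxolan-2-yl)ethyl acetate
Conditions: CBr4, (n-Oct)3P, toluene, 70 °C
Reagents that add atoms: carbon tetrabromide, BrC(Br)(Br)Br
Why: Appel-type bromination with a small trialkylphosphine, bromide displacing the C12 oxyphosphonium group by SN2 with inversion, so the (12R) hydroxyl cis to the ethyl group should become the (12S) bromide trans to it.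

Step 15
Reactants: 29 (1R)-1-[(2R,7S,8R)-7-bromo-8-ethyl-3,6,7,8-tetrahydro-2H-oxocin-2-yl]-2-(1,3-dioxolan-2-yl)ethyl acetate
Product: 30 (1R)-1-[(2R,7S,8R)-7-bromo-8-ethyl-3,6,7,8-tetrahydro-2H-oxocin-2-yl]-3-oxopropyl acetate
Conditions: TFA–H2O (9:1), CH2Cl2, 0 °C → rt; used crude
Reagents that add atoms: water, O
Why: Acid-catalysed acetal hydrolysis should release the C4 aldehyde under conditions that leave the secondary acetate and bromide untouched, and the β-acetoxy aldehyde is carried on at once without exposure to base.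

Step 16
Reactants: 30 (1R)-1-[(2R,7S,8R)-7-bromo-8-ethyl-3,6,7,8-tetrahydro-2H-oxocin-2-yl]-3-oxopropyl acetate
Product: 31 (1R,3E)-1-[(2R,7S,8R)-7-bromo-8-ethyl-3,6,7,8-tetrahydro-2H-oxocin-2-yl]-4-iodobut-3-en-1-yl acetate
Conditions: CrCl2, CHI3, dioxane–THF (6:1), 0 °C → rt
Reagents that add atoms: iodoform, IC(I)I
Why: Takai olefination, the gem-dichromium species from CHI3/CrCl2 adding to the aldehyde and eliminating to the E-vinyl iodide under non-basic conditions that spare the β-acetate and the secondary bromide.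

Step 17
Reactants: 31 (1R,3E)-1-[(2R,7S,8R)-7-bromo-8-ethyl-3,6,7,8-tetrahydro-2H-oxocin-2-yl]-4-iodobut-3-en-1-yl acetate; 32 ethynyltrimethylsilane
Product: 33 (1R,3E)-1-[(2R,7S,8R)-7-bromo-8-ethyl-3,6,7,8-tetrahydro-2H-oxocin-2-yl]-6-(trimethylsilyl)hex-3-en-5-yn-1-yl acetate
Conditions: PdCl2(PPh3)2 (cat.), CuI (cat.), Et3N, THF, rt
Reagents that add atoms: none
Why: Sonogashira coupling joins the vinyl iodide to the terminal alkyne with retention of the E geometry at room temperature, where the secondary alkyl bromide does not undergo oxidative addition.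

Step 18
Reactants: 33 (1R,3E)-1-[(2R,7S,8R)-7-bromo-8-ethyl-3,6,7,8-tetrahydro-2H-oxocin-2-yl]-6-(trimethylsilyl)hex-3-en-5-yn-1-yl acetate
Product: 34 (1R,3E)-1-[(2R,7S,8R)-7-bromo-8-ethyl-3,6,7,8-tetrahydro-2H-oxocin-2-yl]hex-3-en-5-yn-1-yl acetate (target)
Conditions: TBAF, AcOH, THF, 0 °C
Reagents that add atoms: none
Why: Fluoride-induced protodesilylation of the alkynylsilane, buffered with acetic acid so that the acetate and the secondary bromide do not meet free base, should give the target.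

**Compound list**

1 | allyl 4-methoxybenzyl ether | C=CCOCc1ccc(OC)cc1 | starting material
2 | (−)-B-methoxydiisopinocampheylborane, from (+)-α-pinene | COB([C@@H]1C[C@@H]2C[C@H]([C@H]1C)C2(C)C)[C@@H]1C[C@@H]2C[C@H]([C@H]1C)C2(C)C | starting material
3 | propanal | CCC=O | starting material
4 | lithiated allyl ether, (Z)-3-[(4-methoxybenzyl)oxy]allyllithium (in flask) | [Li+].[CH2-]/C=C\OCc1ccc(OC)cc1 | intermediate
5 | borate complex, lithium (Z)-[3-(4-methoxybenzyloxy)allyl](methoxy)diisopinocampheylborate (in flask) | [Li+].CO[B-](C/C=C\OCc1ccc(OC)cc1)([C@@H]1C[C@@H]2C[C@H]([C@H]1C)C2(C)C)[C@@H]1C[C@@H]2C[C@H]([C@H]1C)C2(C)C | intermediate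
6 | Z-alkoxyallylborane, (Z)-[3-(4-methoxybenzyloxy)allyl]diisopinocampheylborane (in flask) | COc1ccc(CO/C=C\CB([C@@H]2C[C@@H]3C[C@H]([C@H]2C)C3(C)C)[C@@H]2C[C@@H]3C[C@H]([C@H]2C)C3(C)C)cc1 | intermediate
7 | borinate adduct, (3R,4R)-4-[(4-methoxybenzyl)oxy]hex-5-en-3-yl diisopinocampheylborinate (in flask) | O([C@H](CC)[C@H](OCc1ccc(OC)cc1)C=C)B([C@@H]1C[C@@H]2C[C@H]([C@H]1C)C2(C)C)[C@@H]1C[C@@H]2C[C@H]([C@H]1C)C2(C)C | intermediate
8 | (3R,4R)-4-[(4-methoxybenzyl)oxy]hex-5-en-3-ol | O[C@H](CC)[C@H](OCc1ccc(OC)cc1)C=C | intermediate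
9 | 2-chloro-N,N-dimethylacetamide | CN(C)C(=O)CCl | starting material
10 | 2-{[(3R,4R)-4-[(4-methoxybenzyl)oxy]hex-5-en-3-yl]oxy}-N,N-dimethylacetamide | CN(C)C(=O)CO[C@H](CC)[C@H](OCc1ccc(OC)cc1)C=C | intermediate
11 | alkyldicyclohexylborane, C10 dicyclohexylboryl adduct of 10 (in flask) | CN(C)C(=O)CO[C@H](CC)[C@H](OCc1ccc(OC)cc1)CCB(C1CCCCC1)C1CCCCC1 | intermediate
12 | 2-{[(3R,4R)-6-hydroxy-4-[(4-methoxybenzyl)oxy]hexan-3-yl]oxy}-N,N-dimethylacetamide | CN(C)C(=O)CO[C@H](CC)[C@H](OCc1ccc(OC)cc1)CCO | intermediate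
13 | 2-{[(3R,4R)-6-iodo-4-[(4-methoxybenzyl)oxy]hexan-3-yl]oxy}-N,N-dimethylacetamide | CN(C)C(=O)CO[C@H](CC)[C@H](OCc1ccc(OC)cc1)CCI | intermediate
14 | [(3R,4R)-4-[2-(dimethylamino)-2-oxoethoxy]-3-[(4-methoxybenzyl)oxy]hexyl]triphenylphosphonium iodide | CN(C)C(=O)CO[C@H](CC)[C@H](OCc1ccc(OC)cc1)CC[P+](c1ccccc1)(c1ccccc1)c1ccccc1.[I-] | intermediate
15 | (tert-butyldimethylsilyloxy)acetaldehyde | CC(C)(C)[Si](C)(C)OCC=O | starting material
16 | phosphonium ylide of 14 (in flask) | CN(C)C(=O)CO[C@H](CC)[C@H](OCc1ccc(OC)cc1)CC=P(c1ccccc1)(c1ccccc1)c1ccccc1 | intermediate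
17 | 2-{[(3R,4R,6Z)-8-[(tert-butyldimethylsilyl)oxy]-4-[(4-methoxybenzyl)oxy]oct-6-en-3-yl]oxy}-N,N-dimethylacetamide | CN(C)C(=O)CO[C@H](CC)[C@H](OCc1ccc(OC)cc1)C/C=C\CO[Si](C)(C)C(C)(C)C | intermediate
18 | 2-{[(3R,4R,6Z)-8-hydroxy-4-[(4-methoxybenzyl)oxy]oct-6-en-3-yl]oxy}-N,N-dimethylacetamide | CN(C)C(=O)CO[C@H](CC)[C@H](OCc1ccc(OC)cc1)C/C=C\CO | intermediate
19 | allylic mesylate, (2Z,5R,6R)-6-[2-(dimethylamino)-2-oxoethoxy]-5-[(4-methoxybenzyl)oxy]oct-2-en-1-yl methanesulfonate (in flask) | CN(C)C(=O)CO[C@H](CC)[C@H](OCc1ccc(OC)cc1)C/C=C\COS(C)(=O)=O | intermediate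
20 | 2-{[(3R,4R,6Z)-8-chloro-4-[(4-methoxybenzyl)oxy]oct-6-en-3-yl]oxy}-N,N-dimethylacetamide (key-step precursor) | CN(C)C(=O)CO[C@H](CC)[C@H](OCc1ccc(OC)cc1)C/C=C\CCl | intermediate
21 | lithium amide enolate of 20, Z(O) geometry (in flask) | [Li]O/C(N(C)C)=C\O[C@H](CC)[C@H](OCc1ccc(OC)cc1)C/C=C\CCl | intermediate
22 | (2R,7R,8R)-8-ethyl-7-[(4-methoxybenzyl)oxy]-N,N-dimethyl-3,6,7,8-tetrahydro-2H-oxocine-2-carboxamide (key-step product) | CN(C)C(=O)[C@H]1C/C=C\C[C@@H](OCc2ccc(OC)cc2)[C@@H](CC)O1 | intermediate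
23 | (1,3-dioxolan-2-ylmethyl)magnesium bromide | Br[Mg]CC1OCCO1 | starting material
24 | magnesium hemiaminal from 22 and 23 (in flask; aminal carbon unassigned, either epimer collapses to 25) | CN(C)C(O[Mg]Br)(CC1OCCO1)[C@H]1C/C=C\C[C@@H](OCc2ccc(OC)cc2)[C@@H](CC)O1 | intermediate
25 | 2-(1,3-dioxolan-2-yl)-1-[(2R,7R,8R)-8-ethyl-7-[(4-methoxybenzyl)oxy]-3,6,7,8-tetrahydro-2H-oxocin-2-yl]ethan-1-one | O=C(CC1OCCO1)[C@H]1C/C=C\C[C@@H](OCc2ccc(OC)cc2)[C@@H](CC)O1 | intermediate
26 | (1R)-2-(1,3-dioxolan-2-yl)-1-[(2R,7R,8R)-8-ethyl-7-[(4-methoxybenzyl)oxy]-3,6,7,8-tetrahydro-2H-oxocin-2-yl]ethan-1-ol | C1COC(C[C@@H](O)[C@H]2C/C=C\C[C@@H](OCc3ccc(OC)cc3)[C@@H](CC)O2)O1 | intermediate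
27 | (1R)-2-(1,3-dioxolan-2-yl)-1-[(2R,7R,8R)-8-ethyl-7-[(4-methoxybenzyl)oxy]-3,6,7,8-tetrahydro-2H-oxocin-2-yl]ethyl acetate | C1COC(C[C@@H](OC(C)=O)[C@H]2C/C=C\C[C@@H](OCc3ccc(OC)cc3)[C@@H](CC)O2)O1 | intermediate
28 | (1R)-2-(1,3-dioxolan-2-yl)-1-[(2R,7R,8R)-8-ethyl-7-hydroxy-3,6,7,8-tetrahydro-2H-oxocin-2-yl]ethyl acetate | C1COC(C[C@@H](OC(C)=O)[C@H]2C/C=C\C[C@@H](O)[C@@H](CC)O2)O1 | intermediate
29 | (1R)-1-[(2R,7S,8R)-7-bromo-8-ethyl-3,6,7,8-tetrahydro-2H-oxocin-2-yl]-2-(1,3-dioxolan-2-yl)ethyl acetate | C1COC(C[C@@H](OC(C)=O)[C@H]2C/C=C\C[C@H](Br)[C@@H](CC)O2)O1 | intermediate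
30 | (1R)-1-[(2R,7S,8R)-7-bromo-8-ethyl-3,6,7,8-tetrahydro-2H-oxocin-2-yl]-3-oxopropyl acetate | O=CC[C@@H](OC(C)=O)[C@H]1C/C=C\C[C@H](Br)[C@@H](CC)O1 | intermediate
31 | (1R,3E)-1-[(2R,7S,8R)-7-bromo-8-ethyl-3,6,7,8-tetrahydro-2H-oxocin-2-yl]-4-iodobut-3-en-1-yl acetate | I/C=C/C[C@@H](OC(C)=O)[C@H]1C/C=C\C[C@H](Br)[C@@H](CC)O1 | intermediate
32 | ethynyltrimethylsilane | C#C[Si](C)(C)C | starting material
33 | (1R,3E)-1-[(2R,7S,8R)-7-bromo-8-ethyl-3,6,7,8-tetrahydro-2H-oxocin-2-yl]-6-(trimethylsilyl)hex-3-en-5-yn-1-yl acetate | C[Si](C)(C)C#C/C=C/C[C@@H](OC(C)=O)[C@H]1C/C=C\C[C@H](Br)[C@@H](CC)O1 | intermediate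
34 | (1R,3E)-1-[(2R,7S,8R)-7-bromo-8-ethyl-3,6,7,8-tetrahydro-2H-oxocin-2-yl]hex-3-en-5-yn-1-yl acetate | C#C/C=C/C[C@@H](OC(C)=O)[C@H]1C/C=C\C[C@H](Br)[C@@H](CC)O1 | target

**Step count and risks**

Total step count: 18. Longest linear sequence: 18 steps (1 → 34).

Steps most likely to fail:

1. Step 9 (ring closure). The enolate may attack C10 in an SN2′ sense to close a six-membered ring, alkylate a second molecule, or close the oxocene with incomplete cis selectivity. The fallback changes the ring-forming bond to C9=C10; it sets out from alcohol 12 and comes back at oxocene amide 22. Oxidation of 12 with Dess–Martin periodinane would give the aldehyde F1, Wittig methylenation (Ph3P=CH2) the terminal alkene F2, and allylation of its amide enolate (LiHMDS, allyl iodide) the diene F3 together with its C7 epimer. Ring-closing metathesis (second-generation Grubbs catalyst, dilute CH2Cl2, 40 °C) would then give 22. This fallback has no built-in control at C7: the epimers would be separated at the diene or ring stage, and the trans ring amide equilibrated with base toward the cis isomer, which is expected to be favoured.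

2. Step 14 (bromination at C12). The hindered oxyphosphonium intermediate may eliminate to a ring diene, or the ring oxygen may participate and give substitution with retention. The fallback separates activation from displacement; it sets out from alcohol 28 and comes back at bromide 29. Chloromethanesulfonyl chloride and 2,6-lutidine (CH2Cl2, 0 °C) would give the chloromethanesulfonate F4, and n-Bu4NBr in THF would displace it by SN2 with inversion under neutral conditions.

3. Step 15 (aldehyde release). Once the aldehyde is free, acetic acid may be lost by β-elimination to an enal, or the acetate may be hydrolysed during a slow acetal cleavage. The fallback unmasks and consumes the aldehyde before the acetate exists; it sets out from alcohol 26 and comes back at vinyl iodide 31. Aqueous acid would give the hydroxy aldehyde F5, Takai olefination the iodo alcohol F6, acetylation the acetate F7, DDQ the C12 alcohol F8, and CBr4/(n-Oct)3P would then give 31 with inversion at C12.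

Further compounds
F1 | step 9 | 2-{[(3R,4R)-4-[(4-methoxybenzyl)oxy]-6-oxohexan-3-yl]oxy}-N,N-dimethylacetamide | CN(C)C(=O)CO[C@H](CC)[C@H](OCc1ccc(OC)cc1)CC=O
F2 | step 9 | 2-{[(3R,4R)-4-[(4-methoxybenzyl)oxy]hept-6-en-3-yl]oxy}-N,N-dimethylacetamide | CN(C)C(=O)CO[C@H](CC)[C@H](OCc1ccc(OC)cc1)CC=C
F3 | step 9 | (2R)-2-{[(3R,4R)-4-[(4-methoxybenzyl)oxy]hept-6-en-3-yl]oxy}-N,N-dimethylpent-4-enamide | CN(C)C(=O)[C@@H](CC=C)O[C@H](CC)[C@H](OCc1ccc(OC)cc1)CC=C
F4 | step 14 | (1R)-1-[(2R,7R,8R)-7-{[(chloromethyl)sulfonyl]oxy}-8-ethyl-3,6,7,8-tetrahydro-2H-oxocin-2-yl]-2-(1,3-dioxolan-2-yl)ethyl acetate | C1COC(C[C@@H](OC(C)=O)[C@H]2C/C=C\C[C@@H](OS(=O)(=O)CCl)[C@@H](CC)O2)O1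
F5 | step 15 | (3R)-3-[(2R,7R,8R)-8-ethyl-7-[(4-methoxybenzyl)oxy]-3,6,7,8-tetrahydro-2H-oxocin-2-yl]-3-hydroxypropanal | O=CC[C@@H](O)[C@H]1C/C=C\C[C@@H](OCc2ccc(OC)cc2)[C@@H](CC)O1
F6 | step 15 | (1R,3E)-1-[(2R,7R,8R)-8-ethyl-7-[(4-methoxybenzyl)oxy]-3,6,7,8-tetrahydro-2H-oxocin-2-yl]-4-iodobut-3-en-1-ol | I/C=C/C[C@@H](O)[C@H]1C/C=C\C[C@@H](OCc2ccc(OC)cc2)[C@@H](CC)O1
F7 | step 15 | (1R,3E)-1-[(2R,7R,8R)-8-ethyl-7-[(4-methoxybenzyl)oxy]-3,6,7,8-tetrahydro-2H-oxocin-2-yl]-4-iodobut-3-en-1-yl acetate | I/C=C/C[C@@H](OC(C)=O)[C@H]1C/C=C\C[C@@H](OCc2ccc(OC)cc2)[C@@H](CC)O1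
F8 | step 15 | (1R,3E)-1-[(2R,7R,8R)-8-ethyl-7-hydroxy-3,6,7,8-tetrahydro-2H-oxocin-2-yl]-4-iodobut-3-en-1-yl acetate | I/C=C/C[C@@H](OC(C)=O)[C@H]1C/C=C\C[C@@H](O)[C@@H](CC)O1
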